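**Retrosynthetic overview**

1. Final step: one palladium-catalysed three-component union of the iodo-enyne acetate 15, CO and the lactone vinylstannane 23 closes the cyclopentenone (C9–C10 and C8–C9, C9 from CO) and forms the C6–C7 diene bond with 7Z geometry.
2. 15 comes from a tertiary carbinol carrying two differentiated alkynes (Takano–Yadav alkynol synthesis on a Sharpless epoxy chloride, then iodoalkyne to Z-vinyl iodide).
3. The epoxy alcohol comes from a Z-enynol assembled from hept-1-yne, 4-chlorobut-2-yn-1-ol and ethynyl(trimethyl)silane.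
4. 23 comes from succinic anhydride and ethynyl(trimethyl)silane by ynone transfer hydrogenation, lactonisation and hydrostannation.
5. Ring order: the γ-lactone is made first (side branch); the cyclopentenone is formed last, in the union step.

Assumption: carbon labels C5–C15 in the text follow prostanoid numbering of the target (C12 = acetoxy-bearing ring carbon, C9 = ring C=O, C7=C8 = exocyclic alkene, C5=C6 = E-alkene); gases, solvents and common reagents are taken as available.

**Route**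

Step 1
Reactants: 1 hept-1-yne; 2 4-chlorobut-2-yn-1-ol
Product: 3 undeca-2,5-diyn-1-ol
Conditions: CuI (10 mol %), n-Bu4NI (10 mol %), Cs2CO3 (1.5 equiv), DMF, rt
Reagents that add atoms: none
Why: Copper-acetylide SN2 alkylation of a primary propargylic chloride (Jeffery-type skipped-diyne synthesis) tolerates the free hydroxyl and gives the 1,4-diyne without allene formation.

Step 2
Reactants: 3 undeca-2,5-diyn-1-ol
Product: 5 (2Z)-3-iodoundec-2-en-5-yn-1-ol, via vinylalanate 4 (not isolated)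
Conditions: NaAlH2(OCH2CH2OMe)2 (1.6 equiv), THF, 0 °C → rt; EtOAc; then I2, THF, −78 → 0 °C
Reagents that add atoms: iodine, [I][I]
Why: Hydroxyl-directed trans-hydroalumination puts aluminium on C3 of the propargylic alkyne only (cyclic alkoxyaluminate), and iodinolysis with retention gives the (Z)-3-iodo allylic alcohol while the remote alkyne is untouched.

Step 3
Reactants: 5 (2Z)-3-iodoundec-2-en-5-yn-1-ol; 6 ethynyl(trimethyl)silane
Product: 7 (2Z)-3-(oct-2-yn-1-yl)-5-(trimethylsilyl)pent-2-en-4-yn-1-ol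
Conditions: PdCl2(PPh3)2 (3 mol %), CuI (6 mol %), i-Pr2NH, THF, rt
Reagents that add atoms: none
Why: Sonogashira coupling of the alkenyl iodide proceeds with retention of alkene geometry, so the silylalkynyl group ends cis to CH2OH.

Step 4
Reactants: 7 (2Z)-3-(oct-2-yn-1-yl)-5-(trimethylsilyl)pent-2-en-4-yn-1-ol
Product: 8 (2Z)-3-[(2Z)-oct-2-en-1-yl]-5-(trimethylsilyl)pent-2-en-4-yn-1-ol
Conditions: H2 (1 atm, stopped at 1.0 equiv uptake), Pd/CaCO3–Pb(OAc)2 (Lindlar), quinoline, EtOAc–hexane, rt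
Reagents that add atoms: none
Why: Lindlar semihydrogenation adds H2 syn to the unhindered dialkyl alkyne to set the (Z)-octenyl alkene, while trimethylsilyl-capped enynes are known to survive these conditions.

Step 5
Reactants: 8 (2Z)-3-[(2Z)-oct-2-en-1-yl]-5-(trimethylsilyl)pent-2-en-4-yn-1-ol
Product: 9 [(2S,3R)-3-[(2Z)-oct-2-en-1-yl]-3-[(trimethylsilyl)ethynyl]oxiran-2-yl]methanol
Conditions: Ti(OiPr)4 (0.2 equiv), L-(+)-diethyl tartrate (0.24 equiv), t-BuOOH (2 equiv), 4 Å MS, CH2Cl2, −20 °C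
Reagents that add atoms: tert-butyl hydroperoxide, CC(C)(C)OO
Why: Katsuki–Sharpless asymmetric epoxidation, in which L-(+)-tartrate attacks the same alkene face as in nerol (which gives the 2S,3R epoxide), sets the future C12 C–O stereocentre (expected above 90% ee); the isolated Z-alkene is not allylic to OH and is not epoxidised.

Step 6
Reactants: 9 [(2S,3R)-3-[(2Z)-oct-2-en-1-yl]-3-[(trimethylsilyl)ethynyl]oxiran-2-yl]methanol
Product: 10 (2R,3R)-2-(chloromethyl)-3-[(2Z)-oct-2-en-1-yl]-3-[(trimethylsilyl)ethynyl]oxirane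
Conditions: PPh3, CCl4, NaHCO3 (cat.), reflux
Reagents that add atoms: tetrachloromethane, ClC(Cl)(Cl)Cl
Why: Appel chlorination converts the primary alcohol into the chloride under neutral conditions that leave the epoxide and both stereocentres intact (the descriptor at C2 changes only because of CIP priorities).

Step 7
Reactants: 10 (2R,3R)-2-(chloromethyl)-3-[(2Z)-oct-2-en-1-yl]-3-[(trimethylsilyl)ethynyl]oxirane
Product: 12 (3R,5Z)-1-iodo-3-[(trimethylsilyl)ethynyl]undec-5-en-1-yn-3-ol, via dilithio alkynolate 11 (not isolated)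
Conditions: n-BuLi (3.3 equiv), THF, −78 → −30 °C; then I2 (1.4 equiv), THF, −78 → 0 °C
Reagents that add atoms: iodine, [I][I]
Why: Takano–Yadav alkynol synthesis (base-induced epoxide opening from the α-chloro carbanion, then loss of HCl) gives the lithium acetylide of the tertiary propargylic alkoxide without breaking the C3–O bond, so configuration is retained; the acetylide is iodinated in the same flask and the silyl cap keeps the two alkynes distinguishable.

Step 8
Reactants: 12 (3R,5Z)-1-iodo-3-[(trimethylsilyl)ethynyl]undec-5-en-1-yn-3-ol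
Product: 13 (1Z,3S,5Z)-1-iodo-3-[(trimethylsilyl)ethynyl]undeca-1,5-dien-3-ol
Conditions: 2-nitrobenzenesulfonohydrazide (3 equiv), Et3N, THF–i-PrOH, rt, dark
Reagents that add atoms: none
Why: Diimide reduction transfers H2 syn to the iodoalkyne faster than to the hindered silylalkyne or the Z-disubstituted alkene, giving the (Z)-vinyl iodide.

Step 9
Reactants: 13 (1Z,3S,5Z)-1-iodo-3-[(trimethylsilyl)ethynyl]undeca-1,5-dien-3-ol
Product: 14 (1Z,3S,5Z)-3-ethynyl-1-iodoundeca-1,5-dien-3-ol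
Conditions: K2CO3 (0.3 equiv), MeOH, 0 °C → rt
Reagents that add atoms: none
Why: Mild methanolysis cleaves the C(sp)–Si bond and leaves the vinyl iodide and the carbinol centre untouched.

Step 10
Reactants: 14 (1Z,3S,5Z)-3-ethynyl-1-iodoundeca-1,5-dien-3-ol
Product: 15 (1Z,3S,5Z)-3-ethynyl-1-iodoundeca-1,5-dien-3-yl acetate
Conditions: Ac2O (5 equiv), DMAP (1 equiv), Et3N, CH2Cl2, rt → 35 °C
Reagents that add atoms: acetic anhydride, CC(=O)OC(C)=O
Why: DMAP-catalysed acylation works on tertiary propargylic alcohols; acetylating before the union also blocks butenolide formation from the later acylpalladium intermediate.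

Step 11
Reactants: 6 ethynyl(trimethyl)silane; 16 oxolane-2,5-dione (succinic anhydride)
Product: 18 4-oxo-6-(trimethylsilyl)hex-5-ynoic acid, via lithium (trimethylsilyl)acetylide 17 (not isolated)
Conditions: n-BuLi, THF, −78 °C; then added to 16 (1.5 equiv), THF, −78 °C; aq. HCl
Reagents that add atoms: none
Why: Inverse addition of the lithium acetylide to the cyclic anhydride at low temperature stops at the keto carboxylate, giving the ynone acid in one step.

Step 12
Reactants: 18 4-oxo-6-(trimethylsilyl)hex-5-ynoic acid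
Product: 19 methyl 4-oxo-6-(trimethylsilyl)hex-5-ynoate
Conditions: Me3SiCHN2, PhMe–MeOH (4:1), 0 °C
Reagents that add atoms: (trimethylsilyl)diazomethane, C[Si](C)(C)C=[N+]=[N-]
Why: Neutral diazoalkane esterification avoids exposing the silyl ynone to acid or base and frees the catalyst of the next step from a carboxylic acid.

Step 13
Reactants: 19 methyl 4-oxo-6-(trimethylsilyl)hex-5-ynoate
Product: 20 methyl (4R)-4-hydroxy-6-(trimethylsilyl)hex-5-ynoate
Conditions: Ru[(R,R)-TsNCHPhCHPhNH](p-cymene) (1 mol %), i-PrOH, rt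
Reagents that add atoms: none
Why: Noyori–Ikariya asymmetric transfer hydrogenation of the ynone, in which the alkynyl group takes the role of the aryl group and the (R,R) catalyst gives the (R)-propargylic alcohol (typically at least 95% ee), sets the lactone stereocentre.

Step 14
Reactants: 20 methyl (4R)-4-hydroxy-6-(trimethylsilyl)hex-5-ynoate
Product: 21 (5R)-5-[(trimethylsilyl)ethynyl]oxolan-2-one
Conditions: TsOH·H2O (5 mol %), PhMe, rt → 40 °C
Reagents that add atoms: none
Why: Acid-catalysed γ-lactonisation closes the lactone ring with the carbinol C–O bond retained, so the stereocentre is unchanged.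

Step 15
Reactants: 21 (5R)-5-[(trimethylsilyl)ethynyl]oxolan-2-one
Product: 22 (5R)-5-ethynyloxolan-2-one
Conditions: Bu4NF (1.1 equiv), AcOH (1.2 equiv), THF, 0 °C
Reagents that add atoms: none
Why: Buffered fluoride protodesilylation frees the terminal alkyne without opening the lactone or epimerising the propargylic centre.

Step 16
Reactants: 22 (5R)-5-ethynyloxolan-2-one
Product: 23 (5R)-5-[(E)-2-(tributylstannyl)ethenyl]oxolan-2-one
Conditions: Bu3SnH (1.2 equiv), Pd2(dba)3 (1 mol %), Cy3P·HBF4 (4 mol %), i-Pr2NEt (8 mol %), CH2Cl2, 0 °C → rt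
Reagents that add atoms: tributylstannane, CCCC[SnH](CCCC)CCCC
Why: Palladium-catalysed syn-hydrostannation with the bulky Cy3P ligand places tin on the terminal carbon and gives the (E)-vinylstannane.

Step 17
Reactants: 15 (1Z,3S,5Z)-3-ethynyl-1-iodoundeca-1,5-dien-3-yl acetate; 23 (5R)-5-[(E)-2-(tributylstannyl)ethenyl]oxolan-2-one
Product: 24 (5R)-5-[(1E,3Z)-3-[(2S)-2-acetoxy-2-[(2Z)-oct-2-en-1-yl]-5-oxocyclopent-3-en-1-ylidene]prop-1-en-1-yl]oxolan-2-one (target)
Conditions: Pd2(dba)3·CHCl3 (5 mol %), P(2-furyl)3 (20 mol %), CO (1.2 equiv, sealed flask), 23 (1.2 equiv, syringe pump over 3 h), THF, 50 °C, dark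
Reagents that add atoms: carbon monoxide, [C-]#[O+]
Why: Proposed new method: a carbonylative cyclisation–Stille cascade in which zerovalent palladium inserts into the (Z)-alkenyl C–I bond of 15, CO insertion gives the (Z)-enoyl–palladium species, this adds syn across the tethered terminal alkyne in the only geometrically possible 5-exo-dig mode (C8–C9 bond and ring closure, with palladium on the exocyclic carbon cis to the new ketone as an O-chelated alkenylpalladium that should resist a second CO insertion when CO is kept near one equivalent), and stereoretentive transmetalation and reductive elimination with 23 form C6–C7 so that the diene arm must end cis to the ring carbonyl (7Z) while C12 and the lactone centre are untouched; the closest known reaction types are Negishi's cyclic acylpalladation of alkynes (terminated by CO and alcohol), cyclisation–anion-capture cascades and the carbonylative Stille coupling.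

**Compound list**

1 | hept-1-yne | CCCCCC#C | starting material
2 | 4-chlorobut-2-yn-1-ol | OCC#CCCl | starting material
3 | undeca-2,5-diyn-1-ol | CCCCCC#CCC#CCO | intermediate
4 | sodium 2,2-bis(2-methoxyethoxy)-3-(oct-2-yn-1-yl)-2,5-dihydro-1,2-oxaluminol-2-uide (cyclic vinylalanate) | CCCCCC#CCC1=CCO[Al-]1(OCCOC)OCCOC.[Na+] | intermediate (not isolated)
5 | (2Z)-3-iodoundec-2-en-5-yn-1-ol | OC/C=C(\I)CC#CCCCCC | intermediate
6 | ethynyl(trimethyl)silane | C#C[Si](C)(C)C | starting material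
7 | (2Z)-3-(oct-2-yn-1-yl)-5-(trimethylsilyl)pent-2-en-4-yn-1-ol | OC/C=C(\C#C[Si](C)(C)C)CC#CCCCCC | intermediate
8 | (2Z)-3-[(2Z)-oct-2-en-1-yl]-5-(trimethylsilyl)pent-2-en-4-yn-1-ol | OC/C=C(\C#C[Si](C)(C)C)C/C=C\CCCCC | intermediate
9 | [(2S,3R)-3-[(2Z)-oct-2-en-1-yl]-3-[(trimethylsilyl)ethynyl]oxiran-2-yl]methanol | OC[C@@H]1O[C@@]1(C#C[Si](C)(C)C)C/C=C\CCCCC | intermediate
10 | (2R,3R)-2-(chloromethyl)-3-[(2Z)-oct-2-en-1-yl]-3-[(trimethylsilyl)ethynyl]oxirane | ClC[C@@H]1O[C@@]1(C#C[Si](C)(C)C)C/C=C\CCCCC | intermediate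
11 | dilithium (3S,5Z)-3-[(trimethylsilyl)ethynyl]undec-5-en-1-yn-1-id-3-olate | CCCCC/C=C\C[C@@](O[Li])(C#C[Si](C)(C)C)C#C[Li] | intermediate (not isolated)
12 | (3R,5Z)-1-iodo-3-[(trimethylsilyl)ethynyl]undec-5-en-1-yn-3-ol | CCCCC/C=C\C[C@@](O)(C#C[Si](C)(C)C)C#CI | intermediate
13 | (1Z,3S,5Z)-1-iodo-3-[(trimethylsilyl)ethynyl]undeca-1,5-dien-3-ol | CCCCC/C=C\C[C@@](O)(C#C[Si](C)(C)C)/C=C\I | intermediate
14 | (1Z,3S,5Z)-3-ethynyl-1-iodoundeca-1,5-dien-3-ol | CCCCC/C=C\C[C@@](O)(C#C)/C=C\I | intermediate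
15 | (1Z,3S,5Z)-3-ethynyl-1-iodoundeca-1,5-dien-3-yl acetate | CCCCC/C=C\C[C@@](OC(C)=O)(C#C)/C=C\I | intermediate
16 | oxolane-2,5-dione (succinic anhydride) | O=C1CCC(=O)O1 | starting material
17 | lithium (trimethylsilyl)acetylide | [Li]C#C[Si](C)(C)C | intermediate (not isolated)
18 | 4-oxo-6-(trimethylsilyl)hex-5-ynoic acid | OC(=O)CCC(=O)C#C[Si](C)(C)C | intermediate
19 | methyl 4-oxo-6-(trimethylsilyl)hex-5-ynoate | COC(=O)CCC(=O)C#C[Si](C)(C)C | intermediate
20 | methyl (4R)-4-hydroxy-6-(trimethylsilyl)hex-5-ynoate | COC(=O)CC[C@@H](O)C#C[Si](C)(C)C | intermediate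
21 | (5R)-5-[(trimethylsilyl)ethynyl]oxolan-2-one | C[Si](C)(C)C#C[C@H]1CCC(=O)O1 | intermediate
22 | (5R)-5-ethynyloxolan-2-one | C#C[C@H]1CCC(=O)O1 | intermediate
23 | (5R)-5-[(E)-2-(tributylstannyl)ethenyl]oxolan-2-one | CCCC[Sn](CCCC)(CCCC)/C=C/[C@H]1CCC(=O)O1 | intermediate
24 | (5R)-5-[(1E,3Z)-3-[(2S)-2-acetoxy-2-[(2Z)-oct-2-en-1-yl]-5-oxocyclopent-3-en-1-ylidene]prop-1-en-1-yl]oxolan-2-one | CCCCC/C=C\C[C@]1(OC(C)=O)C=CC(=O)/C1=C\C=C\[C@H]1CCC(=O)O1 | target

**Step count and risk**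

Total step count: 17. Longest linear sequence: 11 steps (steps 1–10, then 17); the lactone branch is steps 11–16.

The three steps most likely to fail are 17, 8 and 4.

Step 17 (the new cascade). Risks are direct carbonylative Stille coupling before ring closure, a second CO insertion, and ionisation of the propargylic acetate. The fallback uses the established aldol endgame of the clavulone family; it sets out from 14 and 22 and comes back at 24. Compound 14 is silylated (Et3SiOTf, 2,6-lutidine) to triethyl{[(1Z,3S,5Z)-3-ethynyl-1-iodoundeca-1,5-dien-3-yl]oxy}silane F1. Anti-Markovnikov hydration of its terminal alkyne (dicyclohexylborane, then NaBO3·4H2O) gives (3R,5Z)-3-[(Z)-2-iodoethenyl]-3-[(triethylsilyl)oxy]undec-5-enal F2. An intramolecular Nozaki–Hiyama–Kishi reaction (CrCl2, cat. NiCl2, DMF) closes the ring to (4R)-4-[(2Z)-oct-2-en-1-yl]-4-[(triethylsilyl)oxy]cyclopent-2-en-1-ol F3, and MnO2 oxidises this to (4R)-4-[(2Z)-oct-2-en-1-yl]-4-[(triethylsilyl)oxy]cyclopent-2-en-1-one F4. In parallel, 22 is semihydrogenated (Pd/CaCO3–Pb(OAc)2, quinoline, H2) to (5R)-5-ethenyloxolan-2-one F5, and cross-metathesis with crotonaldehyde (second-generation Hoveyda–Grubbs catalyst, RuCl2(H2IMes)(=CH-C6H4-2-OiPr)) gives (2E)-3-[(2R)-5-oxooxolan-2-yl]prop-2-enal F6. The kinetic enolate of F4 (LiN(i-Pr)2, THF, −78 °C) adds to F6 to give (4S)-5-{(2E)-1-hydroxy-3-[(2R)-5-oxooxolan-2-yl]prop-2-en-1-yl}-4-[(2Z)-oct-2-en-1-yl]-4-[(triethylsilyl)oxy]cyclopent-2-en-1-one F7. Mesylation and elimination (MsCl, Et3N, then DBU) give the dienone as a 7E/7Z mixture; the 7Z isomer, (5R)-5-[(1E,3Z)-3-[(2S)-2-[(2Z)-oct-2-en-1-yl]-5-oxo-2-[(triethylsilyl)oxy]cyclopent-3-en-1-ylidene]prop-1-en-1-yl]oxolan-2-one F8, is separated and the 7E isomer is recycled by photoisomerisation as known for clavulones. HF·pyridine gives (5R)-5-[(1E,3Z)-3-[(2S)-2-hydroxy-2-[(2Z)-oct-2-en-1-yl]-5-oxocyclopent-3-en-1-ylidene]prop-1-en-1-yl]oxolan-2-one F9, and Ac2O/DMAP gives 24.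

Step 8 (diimide reduction). Risks are over-reduction of the Z-octenyl alkene and incomplete conversion. The fallback reverses the order of reduction and iodination; it sets out from 10 and comes back at 13. The Takano–Yadav elimination of 10 (n-BuLi, 3.3 equiv) is quenched with aqueous NH4Cl instead of iodine to give (3S,5Z)-3-[(trimethylsilyl)ethynyl]undec-5-en-1-yn-3-ol F10. Radical anti-hydroindation of the terminal alkyne (HInCl2 from InCl3 and i-Bu2AlH, cat. Et3B, THF, −78 °C) gives dichloro[(1Z,3S,5Z)-3-hydroxy-3-[(trimethylsilyl)ethynyl]undeca-1,5-dien-1-yl]indium F11, which is iodinated in the same flask (I2) with retention to give 13.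

Step 4 (chemoselective semihydrogenation). The risk is partial reduction of the silyl enyne. The fallback installs the Z-alkene on a simple C8 unit before any second alkyne exists; it sets out from 1 and comes back at 8. Compound 1 is hydroxymethylated (n-BuLi, paraformaldehyde) to oct-2-yn-1-ol F12 and semihydrogenated (Pd/CaCO3–Pb(OAc)2, quinoline, H2) to (2Z)-oct-2-en-1-ol F13, which is converted (CBr4, PPh3) into (2Z)-1-bromooct-2-ene F14. Copper-mediated coupling with prop-2-yn-1-ol (CuI, Cs2CO3, DMF) gives (5Z)-undec-5-en-2-yn-1-ol F15. Directed hydroalumination–iodination (NaAlH2(OCH2CH2OMe)2, then I2) gives (2Z,5Z)-3-iodoundeca-2,5-dien-1-ol F16, and Sonogashira coupling with 6 (PdCl2(PPh3)2, CuI, i-Pr2NH) gives 8.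

**Further compounds**

F1 | step 17 | triethyl{[(1Z,3S,5Z)-3-ethynyl-1-iodoundeca-1,5-dien-3-yl]oxy}silane | CCCCC/C=C\C[C@@](O[Si](CC)(CC)CC)(C#C)/C=C\I
F2 | step 17 | (3R,5Z)-3-[(Z)-2-iodoethenyl]-3-[(triethylsilyl)oxy]undec-5-enal | CCCCC/C=C\C[C@@](O[Si](CC)(CC)CC)(CC=O)/C=C\I
F3 | step 17 | (4R)-4-[(2Z)-oct-2-en-1-yl]-4-[(triethylsilyl)oxy]cyclopent-2-en-1-ol (C1 epimers) | CCCCC/C=C\C[C@@]1(O[Si](CC)(CC)CC)CC(O)C=C1
F4 | step 17 | (4R)-4-[(2Z)-oct-2-en-1-yl]-4-[(triethylsilyl)oxy]cyclopent-2-en-1-one | CCCCC/C=C\C[C@@]1(O[Si](CC)(CC)CC)CC(=O)C=C1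
F5 | step 17 | (5R)-5-ethenyloxolan-2-one | C=C[C@H]1CCC(=O)O1
F6 | step 17 | (2E)-3-[(2R)-5-oxooxolan-2-yl]prop-2-enal | O=C/C=C/[C@H]1CCC(=O)O1
F7 | step 17 | (4S)-5-{(2E)-1-hydroxy-3-[(2R)-5-oxooxolan-2-yl]prop-2-en-1-yl}-4-[(2Z)-oct-2-en-1-yl]-4-[(triethylsilyl)oxy]cyclopent-2-en-1-one (diastereomer mixture) | CCCCC/C=C\C[C@@]1(O[Si](CC)(CC)CC)C(C(O)/C=C/[C@H]2CCC(=O)O2)C(=O)C=C1
F8 | step 17 | (5R)-5-[(1E,3Z)-3-[(2S)-2-[(2Z)-oct-2-en-1-yl]-5-oxo-2-[(triethylsilyl)oxy]cyclopent-3-en-1-ylidene]prop-1-en-1-yl]oxolan-2-one | CCCCC/C=C\C[C@]1(O[Si](CC)(CC)CC)C=CC(=O)/C1=C\C=C\[C@H]1CCC(=O)O1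
F9 | step 17 | (5R)-5-[(1E,3Z)-3-[(2S)-2-hydroxy-2-[(2Z)-oct-2-en-1-yl]-5-oxocyclopent-3-en-1-ylidene]prop-1-en-1-yl]oxolan-2-one | CCCCC/C=C\C[C@]1(O)C=CC(=O)/C1=C\C=C\[C@H]1CCC(=O)O1
F10 | step 8 | (3S,5Z)-3-[(trimethylsilyl)ethynyl]undec-5-en-1-yn-3-ol | CCCCC/C=C\C[C@@](O)(C#C[Si](C)(C)C)C#C
F11 | step 8 | dichloro[(1Z,3S,5Z)-3-hydroxy-3-[(trimethylsilyl)ethynyl]undeca-1,5-dien-1-yl]indium | CCCCC/C=C\C[C@@](O)(C#C[Si](C)(C)C)/C=C\[In](Cl)Cl
F12 | step 4 | oct-2-yn-1-ol | CCCCCC#CCO
F13 | step 4 | (2Z)-oct-2-en-1-ol | CCCCC/C=C\CO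
F14 | step 4 | (2Z)-1-bromooct-2-ene | CCCCC/C=C\CBr
F15 | step 4 | (5Z)-undec-5-en-2-yn-1-ol | CCCCC/C=C\CC#CCO
F16 | step 4 | (2Z,5Z)-3-iodoundeca-2,5-dien-1-ol | OC/C=C(\I)C/C=C\CCCCC
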